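The rate constants were drawn at random within sensible limits.

Each flask gets 1.05 reagent per starting material, while each side product takes two.

common to all: time 8.0 h
- green: starting material 0.21 M (fed, over 6.0 h); reagent 0.221 M; all else is in the flask from the start; the feed brings no volume worth counting
- amber: starting material 0.21 M; reagent 0.221 M (fed, over 6.0 h); all else is in the flask from the start; the feed brings no volume worth counting
- ochre: starting material 0.21 M; reagent 0.221 M; everything together at the start

    starting material + reagent → target (k1 = 3.4 × 10⁻⁴ L mol⁻¹ s⁻¹)
    starting material + 2 reagent → side product (k2 = 0.0035 L² mol⁻² s⁻¹)
    2 starting material → self-condensation product (k3 = 0.0020 L mol⁻¹ s⁻¹)
    starting material → decomposition product (k4 = 2.1 × 10⁻⁷ s⁻¹)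

- which flask leads in amount of side product, in percent of the starting material charged ("all alike" within 1.5 percentage points) (green / amber / ochre / all alike)
- how much side product is there at the end, in percent of the starting material charged: green
- how much side product is there at the end, in percent of the starting material charged: amber
- how much side product is there at the end, in percent of the starting material charged: ochre

- in percentages every species weighs as the starting material in it: one self-condensation product counts as two
- two of one species on the left: rate k times its square, two consumed each time
- run time (green): 8.0 h

Write a for starting material and b for reagent, each as a fraction of its charge. Decomposition we drop, since its half-life of 38 d is far longer than the 8.0 h run.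

In its first instants, with a and b both one, ochre stands at 15.7% in what we call the side share: of the starting material leaving at an instant, the fraction taken by the two-reagent step, an instantaneous selectivity. For a later point we guess a = 0.200 and b = 0.7, which reckons to a share of 27.5% for ochre, so we commit to the mean, 21.6%.

Amber opens with b at zero, and so with a side share of zero. Its starting material has a self-condensation half-life of 0.331 h, shorter than the feed. For mid-feed, reckoning self-condensation by itself, we put amber at a = 9.93%, and at b = 0.5 the share reckons to 26.1%. Their product, 2.59%, is our scale for amber.

In green, we set a where feed balances loss. At b of one that gives a = 13.0% and a share of 48.1%, but green would then demand 111% of its reagent charge. So we go round at b = 0.7: a = 16.7%, and the reagent used puts the mean b at 62.2%. Once more with that b: a = 17.7%, and the share is 25.3%. That puts green's share above ochre's mean and amber's product.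

The forecast gives green with 25.5%, amber 4.6% and ochre 20.5%, holding that “feeding starting material into the full reagent charge therefore gives the most side product”.

The simulation gives green in the lead: green 25.2%, ochre 20.8%, amber 5.01%. Our mean for ochre was 21.6%, and amber's product 2.59% is 0.517 of amber's figure. A neighbour of amber is charged with 0.055 M of reagent, 0.262 equiv: at the same a and at b = 0.5 its share reckons to 2.77%, far below the 15.7% of ochre's first instants, and its product is 0.275%. That neighbour ends with 0.656% of side product, and the product is 0.419 of it.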